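The vessel is closed, stirred and held at one temperature. Substrate, catalyst and added ligand go in, and two earlier runs show what became of the substrate.

| setting | Sunday's | Monday's | maple | alder | oak |
|---|---|---|---|---|---|
| substrate | 0.40 M | 0.40 M | 0.40 M | 0.40 M | 0.40 M |
| catalyst | 2 mM | 2 mM | 2.0 mM | 2.0 mM | 2.0 mM |
| added ligand | 1.5 mM | 6.3 mM | 6.0 mM | 2.0 mM | 18 mM |
| remark | run made earlier | run made earlier |  |  |  |
| time |  |  | 25 h | 25 h | 25 h |

| run | time / h | substrate / % | isomer of the product / % | target / % |
|---|---|---|---|---|
| Sunday's | 3.00 | 62.9 | 3.2 | 34.3 |
| Sunday's | 8.00 | 58.6 | 9.3 | 32.3 |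
| Sunday's | 15.0 | 54.9 | 16.0 | 29.6 |
| Sunday's | 25.0 | 50.7 | 21.7 | 27.6 |
| Monday's | 3.00 | 63.3 | 0.7 | 35.2 |
| Monday's | 8.00 | 62.9 | 3.6 | 34.5 |
| Monday's | 15.0 | 61.1 | 6.1 | 34.0 |
| Monday's | 25.0 | 58.6 | 8.8 | 32.4 |

(scatter of a reading: 0.3 percentage points)



1. which of these there is most of at the end, counted by the substrate in it, maple (target / isomer of the product / substrate)
2. which of these there is most of at the end, counted by the substrate in it, alder (target / isomer of the product / substrate)
3. which of these there is most of at the end, counted by the substrate in it, oak (target / isomer of the product / substrate)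
4. amount of the one of these that there is most of at the end, in percent of the substrate charged, maple
5. amount of the one of these that there is most of at the end, in percent of the substrate charged, alder
6. amount of the one of these that there is most of at the end, in percent of the substrate charged, oak

I keep a ledger in fractions of the charge. The substrate-and-target pool divides the same way in both runs at 25 h, with substrate 64.6 % of it. So one entry, the isomer, closes the books.

In Sunday's run the slope of the isomer is 0.0107 /h up to 15.0 h, and the later slope is smaller, at 0.00570 /h. My first answer, a steady drain, therefore fails. I put that slowing back in as a first-order approach to a ceiling, and a straight line of gain against isomer held reaches zero gain at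

ceiling = 29.5 %.

The clock of a flask is the number of relaxation times it has run, ln(ceiling/(ceiling − isomer)). Sunday's reads 1.33 and Monday's 0.355, so the run with more added ligand has the slower clock. I assume that the reciprocal clock rises in a straight line with ligand charged, by 0.431 /mM. Two points cannot test this, and oak lies far beyond them.

Maple: clock 0.372, isomer 9.15 %, substrate 58.7 %, target 32.2 %.

Alder: clock 1.04, isomer 19.0 %, substrate 52.3 %, target 28.7 %.

Oak: clock 0.127, isomer 3.52 %, substrate 62.3 %, target 34.2 %.

Substrate is my largest entry in maple, alder and oak .

The forecast, which calls the drain “essentially irreversibly” where I put a ceiling, names substrate and gives 58.6 % in maple, 52.5 % in alder and 62.2 % in oak.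

The flask gives substrate as the largest entry, with 58.7 % in maple, 51.9 % in alder and 62.5 % in oak .

    substrate ⇌ target (K = 0.550, k = 1.10 /h)
    target + catalyst ⇌ isomer of the product + catalyst, rate k2*[catalyst]*[target] forward; the back reaction follows from the equilibrium constant (K = 1.40, k = 34.0 /M/h)
    isomer of the product + catalyst ⇌ substrate + catalyst, rate k3*[catalyst]*[isomer of the product] forward; the back reaction follows from the equilibrium constant (k = 1.10 /M/h)
    catalyst + added ligand ⇌ idle complex, settled at all times (K = 1100 /M)

Alder's isomer, 19.7 %, reads on my ceiling as a clock of 1.10, against my 1.04. A neighbour of maple takes 2.40 mM of added ligand. The same line gives it a clock of 0.879, so isomer 17.2 % and substrate 53.5 %. That neighbour ends with 18.1 % isomer and 52.9 % substrate.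

All runs stem from a simulated flask from invented constants.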